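**Retrosynthetic overview**
- Target (all-cis indane) ⇐ pentabenzyl 3-aroyl-1H-indene: one hydrogenation adds H2 syn across the tetrasubstituted C1=C2 bond from the face opposite the C3 aryl group and removes all five benzyl ethers.
- Aroylindene ⇐ indenyl triflate + arylstannane + CO (carbonylative Stille). Triflate ⇐ (3R)-2,3-diarylindan-1-one ⇐ achiral 2,3-diarylinden-1-one, by CBS reduction and a stereospecific 1,3-hydrogen shift that moves the carbinol configuration to C3.
- Indenone ⇐ 3-benzylidenephthalide + arylmagnesium bromide: lactone opening unmasks a keto enolate that closes the five-membered carbocycle by intramolecular aldol condensation (C2–C3 bond).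
- Benzylidenephthalide ⇐ 2-bromo-4,6-bis(benzyloxy)benzoic acid (from 5-bromoresorcinol) + 3,5-bis(benzyloxy)phenylacetylene (from methyl 3,5-dihydroxybenzoate); the aryl bromide for the Grignard reagent and the stannane comes from 4-bromophenol.
- Ring order: temporary lactone ring (step 7), then the indene five-membered ring (step 9), the only ring of the target that is built.

Assumption: the SMILES is taken literally; it encodes the (1R,2R,3R) indane in which the 4-hydroxybenzoyl, 3,5-dihydroxyphenyl and 4-hydroxyphenyl groups are all cis, and that isomer is the one made.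

**Step 1**
Reactants: 1 5-bromobenzene-1,3-diol
Product: 2 1,3-bis(benzyloxy)-5-bromobenzene
Conditions: BnBr (2.2 equiv), K2CO3 (3 equiv), DMF, 60 °C
Reagents that add atoms: benzyl bromide, BrCc1ccccc1
Why: Williamson ether synthesis on both phenols; the benzyl ethers survive every later step and leave by hydrogenolysis in step 15.

**Step 2**
Reactants: 2 1,3-bis(benzyloxy)-5-bromobenzene
Product: 4 2,4-bis(benzyloxy)-6-bromobenzaldehyde, via aryl iminium chloride 3 (not isolated)
Conditions: POCl3 (2 equiv), DMF, 0 °C then 80 °C; then ice-water, rt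
Reagents that add atoms: N,N-dimethylformamide, CN(C)C=O; water, O
Why: Vilsmeier–Haack formylation goes para to one benzyloxy group and ortho to the other (next to Br) in preference to the more crowded site between the two ethers, and the iminium salt is hydrolysed on work-up.

**Step 3**
Reactants: 4 2,4-bis(benzyloxy)-6-bromobenzaldehyde
Product: 5 2,4-bis(benzyloxy)-6-bromobenzoic acid
Conditions: NaClO2, NaH2PO4, 2-methyl-2-butene, t-BuOH/THF/H2O, rt
Reagents that add atoms: sodium chlorite, [Na+].[O-]Cl=O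
Why: Pinnick oxidation converts the hindered aldehyde to the acid under buffered conditions while the alkene traps HOCl before it can chlorinate the electron-rich ring.

**Step 4**
Reactants: 6 methyl 3,5-dihydroxybenzoate
Product: 7 methyl 3,5-bis(benzyloxy)benzoate
Conditions: BnBr (2.2 equiv), K2CO3, acetone, reflux
Reagents that add atoms: benzyl bromide, BrCc1ccccc1
Why: Williamson ether synthesis; the ester is inert to carbonate.

**Step 5**
Reactants: 7 methyl 3,5-bis(benzyloxy)benzoate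
Product: 8 [3,5-bis(benzyloxy)phenyl]methanol
Conditions: LiAlH4, THF, 0 °C to rt; then H2O
Reagents that add atoms: none
Why: hydride reduction of the ester to the benzylic alcohol; benzyl aryl ethers are untouched.

**Step 6**
Reactants: 8 [3,5-bis(benzyloxy)phenyl]methanol
Product: 10 1,3-bis(benzyloxy)-5-ethynylbenzene, via aldehyde 9 (not isolated)
Conditions: MnO2 (10 equiv), THF, rt; then dimethyl (1-diazo-2-oxopropyl)phosphonate, K2CO3, MeOH, rt
Reagents that add atoms: dimethyl (1-diazo-2-oxopropyl)phosphonate, CC(=O)C(=[N+]=[N-])P(=O)(OC)OC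
Why: MnO2 oxidises the benzylic alcohol and the aldehyde is homologated in the same flask by the Seyferth–Gilbert reaction in its Ohira–Bestmann form, which adds one carbon and gives the terminal alkyne.

**Step 7**
Reactants: 5 2,4-bis(benzyloxy)-6-bromobenzoic acid; 10 1,3-bis(benzyloxy)-5-ethynylbenzene
Product: 12 (3Z)-5,7-bis(benzyloxy)-3-[3,5-bis(benzyloxy)benzylidene]-2-benzofuran-1(3H)-one, via alkynyl acid 11 (not isolated)
Conditions: CuI (10 mol%), K2CO3 (2 equiv), DMF, 100 °C, argon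
Reagents that add atoms: none
Why: carboxylate-assisted Castro–Stephens-type coupling of the ortho-bromo acid with the copper acetylide, then 5-exo-dig anti addition of the carboxylate to the alkyne (favoured under basic conditions and by the non-donating meta-oxygenated aryl group), gives the Z enol lactone; its alkene geometry is lost in step 9 and does not matter.

**Step 8**
Reactants: 13 4-bromophenol
Product: 14 1-(benzyloxy)-4-bromobenzene
Conditions: BnBr (1.1 equiv), K2CO3, acetone, reflux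
Reagents that add atoms: benzyl bromide, BrCc1ccccc1
Why: Williamson ether synthesis.

**Step 9**
Reactants: 14 1-(benzyloxy)-4-bromobenzene; 12 (3Z)-5,7-bis(benzyloxy)-3-[3,5-bis(benzyloxy)benzylidene]-2-benzofuran-1(3H)-one
Product: 18 4,6-bis(benzyloxy)-2-[3,5-bis(benzyloxy)phenyl]-3-[4-(benzyloxy)phenyl]-1H-inden-1-one, via arylmagnesium bromide 15 (not isolated), via keto enolate 16 (not isolated), via aldol adduct 17 (not isolated)
Conditions: 14 (1.3 equiv), Mg, THF, reflux; add to 12, THF, 0 °C to rt; 1 M HCl quench; crude, p-TsOH·H2O (5 mol%), toluene, 50 °C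
Reagents that add atoms: none
Why: the Grignard reagent opens the enol lactone at its carbonyl group, the released magnesium enolate of the 1,4-diketone attacks the new diaryl ketone in an intramolecular aldol addition that closes the five-membered ring, and acid dehydrates the tertiary doubly benzylic aldol to the achiral indenone (aldol condensation).

**Step 10**
Reactants: 18 4,6-bis(benzyloxy)-2-[3,5-bis(benzyloxy)phenyl]-3-[4-(benzyloxy)phenyl]-1H-inden-1-one
Product: 19 (1S)-4,6-bis(benzyloxy)-2-[3,5-bis(benzyloxy)phenyl]-3-[4-(benzyloxy)phenyl]-1H-inden-1-ol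
Conditions: (R)-2-methyl-CBS-oxazaborolidine (20 mol%), BH3·SMe2 (1.0 equiv), THF, −20 °C; MeOH quench
Reagents that add atoms: none
Why: Corey–Bakshi–Shibata reduction; on the standard model the catalyst binds the carbonyl lone pair on the open benzo-ring side (the 2-aryl-substituted alkene is the large group), so hydride goes to one face and C1 is set as S, a sense to be confirmed on the first run with the antipodal catalyst used if it is reversed.

**Step 11**
Reactants: 19 (1S)-4,6-bis(benzyloxy)-2-[3,5-bis(benzyloxy)phenyl]-3-[4-(benzyloxy)phenyl]-1H-inden-1-ol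
Product: 21 (2R,3R)-4,6-bis(benzyloxy)-2-[3,5-bis(benzyloxy)phenyl]-3-[4-(benzyloxy)phenyl]-2,3-dihydro-1H-inden-1-one, via enol 20 (not isolated)
Conditions: DABCO (0.5 equiv), Et3N/THF (1:1), 60 °C
Reagents that add atoms: none
Why: base-mediated stereospecific 1,3-prototropic shift; the amine removes the acidic indenyl C1–H and returns it within the contact ion pair to the same face at C3, so the carbinol configuration becomes 3R, the enol tautomerises to the ketone and C2 settles trans (its configuration is erased in step 12).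

**Step 12**
Reactants: 21 (2R,3R)-4,6-bis(benzyloxy)-2-[3,5-bis(benzyloxy)phenyl]-3-[4-(benzyloxy)phenyl]-2,3-dihydro-1H-inden-1-one
Product: 23 (1R)-5,7-bis(benzyloxy)-2-[3,5-bis(benzyloxy)phenyl]-1-[4-(benzyloxy)phenyl]-1H-inden-3-yl trifluoromethanesulfonate, via potassium enolate 22 (not isolated)
Conditions: KN(SiMe3)2 (1.05 equiv, added to 21), THF, −78 °C; PhNTf2 (1.2 equiv), −78 to 0 °C; sat. aq NH4Cl
Reagents that add atoms: N-phenylbis(trifluoromethanesulfonimide), O=S(=O)(N(c1ccccc1)S(=O)(=O)C(F)(F)F)C(F)(F)F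
Why: enolate O-sulfonylation; only the C2–H next to the ketone is removed, the aryl-bearing stereocentre is untouched, and avoiding excess base protects the now indenylic C–H.

**Step 13**
Reactants: 14 1-(benzyloxy)-4-bromobenzene
Product: 25 [4-(benzyloxy)phenyl]tributylstannane, via aryllithium 24 (not isolated)
Conditions: n-BuLi (1.05 equiv), THF, −78 °C; Bu3SnCl, −78 °C to rt
Reagents that add atoms: tributyltin chloride, CCCC[Sn](Cl)(CCCC)CCCC
Why: bromine–lithium exchange followed by stannylation of the aryllithium.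

**Step 14**
Reactants: 23 (1R)-5,7-bis(benzyloxy)-2-[3,5-bis(benzyloxy)phenyl]-1-[4-(benzyloxy)phenyl]-1H-inden-3-yl trifluoromethanesulfonate; 25 [4-(benzyloxy)phenyl]tributylstannane
Product: 26 [(1S)-5,7-bis(benzyloxy)-2-[3,5-bis(benzyloxy)phenyl]-1-[4-(benzyloxy)phenyl]-1H-inden-3-yl][4-(benzyloxy)phenyl]methanone
Conditions: Pd(PPh3)4 (5 mol%), LiCl (3 equiv), CO (3 atm), THF, 60 °C
Reagents that add atoms: carbon monoxide, [C-]#[O+]
Why: carbonylative Stille coupling (oxidative addition of the enol triflate to zerovalent palladium, CO insertion, transmetalation, reductive elimination) gives the aryl ketone under base-free conditions that leave the acidic stereogenic C–H alone; the descriptor changes from R to S only because of CIP priorities.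

**Step 15**
Reactants: 26 [(1S)-5,7-bis(benzyloxy)-2-[3,5-bis(benzyloxy)phenyl]-1-[4-(benzyloxy)phenyl]-1H-inden-3-yl][4-(benzyloxy)phenyl]methanone
Product: 27 (4-hydroxyphenyl)[(1R,2R,3R)-2-(3,5-dihydroxyphenyl)-4,6-dihydroxy-3-(4-hydroxyphenyl)-2,3-dihydro-1H-inden-1-yl]methanone
Conditions: H2 (4 atm), 10% Pd/C, EtOAc/MeOH (1:1), rt
Reagents that add atoms: none
Why: heterogeneous hydrogenation adds both hydrogens syn to the enone C=C from the face opposite the C3 aryl group, which sets C1 and C2 so that all three substituents are cis (1R,2R,3R), while the same catalyst hydrogenolyses the five benzyl ethers under neutral conditions that do not epimerise C1.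

**Compound list**
1 | 5-bromobenzene-1,3-diol | Oc1cc(O)cc(Br)c1 | starting material
2 | 1,3-bis(benzyloxy)-5-bromobenzene | Brc1cc(OCc2ccccc2)cc(OCc2ccccc2)c1 | intermediate
3 | [2,4-bis(benzyloxy)-6-bromophenyl]methylidene(dimethyl)ammonium chloride | C[N+](C)=Cc1c(Br)cc(OCc2ccccc2)cc1OCc1ccccc1.[Cl-] | intermediate (not isolated)
4 | 2,4-bis(benzyloxy)-6-bromobenzaldehyde | O=Cc1c(Br)cc(OCc2ccccc2)cc1OCc1ccccc1 | intermediate
5 | 2,4-bis(benzyloxy)-6-bromobenzoic acid | OC(=O)c1c(Br)cc(OCc2ccccc2)cc1OCc1ccccc1 | intermediate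
6 | methyl 3,5-dihydroxybenzoate | COC(=O)c1cc(O)cc(O)c1 | starting material
7 | methyl 3,5-bis(benzyloxy)benzoate | COC(=O)c1cc(OCc2ccccc2)cc(OCc2ccccc2)c1 | intermediate
8 | [3,5-bis(benzyloxy)phenyl]methanol | OCc1cc(OCc2ccccc2)cc(OCc2ccccc2)c1 | intermediate
9 | 3,5-bis(benzyloxy)benzaldehyde | O=Cc1cc(OCc2ccccc2)cc(OCc2ccccc2)c1 | intermediate (not isolated)
10 | 1,3-bis(benzyloxy)-5-ethynylbenzene | C#Cc1cc(OCc2ccccc2)cc(OCc2ccccc2)c1 | intermediate
11 | 2,4-bis(benzyloxy)-6-{[3,5-bis(benzyloxy)phenyl]ethynyl}benzoic acid (present as its carboxylate) | OC(=O)c1c(C#Cc2cc(OCc3ccccc3)cc(OCc3ccccc3)c2)cc(OCc2ccccc2)cc1OCc1ccccc1 | intermediate (not isolated)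
12 | (3Z)-5,7-bis(benzyloxy)-3-[3,5-bis(benzyloxy)benzylidene]-2-benzofuran-1(3H)-one | O=C1O/C(=C\c2cc(OCc3ccccc3)cc(OCc3ccccc3)c2)c2cc(OCc3ccccc3)cc(OCc3ccccc3)c12 | intermediate
13 | 4-bromophenol | Oc1ccc(Br)cc1 | starting material
14 | 1-(benzyloxy)-4-bromobenzene | Brc1ccc(OCc2ccccc2)cc1 | intermediate
15 | [4-(benzyloxy)phenyl]magnesium bromide | Br[Mg]c1ccc(OCc2ccccc2)cc1 | intermediate (not isolated)
16 | bromomagnesium enolate of 1-{3,5-bis(benzyloxy)-2-[4-(benzyloxy)benzoyl]phenyl}-2-[3,5-bis(benzyloxy)phenyl]ethan-1-one | Br[Mg]OC(=Cc1cc(OCc2ccccc2)cc(OCc2ccccc2)c1)c1cc(OCc2ccccc2)cc(OCc2ccccc2)c1C(=O)c1ccc(OCc2ccccc2)cc1 | intermediate (not isolated)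
17 | 4,6-bis(benzyloxy)-2-[3,5-bis(benzyloxy)phenyl]-3-[4-(benzyloxy)phenyl]-3-hydroxy-2,3-dihydro-1H-inden-1-one (diastereomer mixture) | O=C1C(c2cc(OCc3ccccc3)cc(OCc3ccccc3)c2)C(O)(c2ccc(OCc3ccccc3)cc2)c2c(OCc3ccccc3)cc(OCc3ccccc3)cc12 | intermediate (not isolated)
18 | 4,6-bis(benzyloxy)-2-[3,5-bis(benzyloxy)phenyl]-3-[4-(benzyloxy)phenyl]-1H-inden-1-one | O=C1C(c2cc(OCc3ccccc3)cc(OCc3ccccc3)c2)=C(c2ccc(OCc3ccccc3)cc2)c2c(OCc3ccccc3)cc(OCc3ccccc3)cc12 | intermediate
19 | (1S)-4,6-bis(benzyloxy)-2-[3,5-bis(benzyloxy)phenyl]-3-[4-(benzyloxy)phenyl]-1H-inden-1-ol | O[C@@H]1C(c2cc(OCc3ccccc3)cc(OCc3ccccc3)c2)=C(c2ccc(OCc3ccccc3)cc2)c2c(OCc3ccccc3)cc(OCc3ccccc3)cc12 | intermediate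
20 | (1S)-5,7-bis(benzyloxy)-2-[3,5-bis(benzyloxy)phenyl]-1-[4-(benzyloxy)phenyl]-1H-inden-3-ol (enol of 21) | OC1=C(c2cc(OCc3ccccc3)cc(OCc3ccccc3)c2)[C@H](c2ccc(OCc3ccccc3)cc2)c2c(OCc3ccccc3)cc(OCc3ccccc3)cc12 | intermediate (not isolated)
21 | (2R,3R)-4,6-bis(benzyloxy)-2-[3,5-bis(benzyloxy)phenyl]-3-[4-(benzyloxy)phenyl]-2,3-dihydro-1H-inden-1-one (2,3-trans) | O=C1[C@@H](c2cc(OCc3ccccc3)cc(OCc3ccccc3)c2)[C@H](c2ccc(OCc3ccccc3)cc2)c2c(OCc3ccccc3)cc(OCc3ccccc3)cc12 | intermediate
22 | potassium (1S)-5,7-bis(benzyloxy)-2-[3,5-bis(benzyloxy)phenyl]-1-[4-(benzyloxy)phenyl]-1H-inden-3-olate | [K+].[O-]C1=C(c2cc(OCc3ccccc3)cc(OCc3ccccc3)c2)[C@H](c2ccc(OCc3ccccc3)cc2)c2c(OCc3ccccc3)cc(OCc3ccccc3)cc12 | intermediate (not isolated)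
23 | (1R)-5,7-bis(benzyloxy)-2-[3,5-bis(benzyloxy)phenyl]-1-[4-(benzyloxy)phenyl]-1H-inden-3-yl trifluoromethanesulfonate | O=S(=O)(OC1=C(c2cc(OCc3ccccc3)cc(OCc3ccccc3)c2)[C@H](c2ccc(OCc3ccccc3)cc2)c2c(OCc3ccccc3)cc(OCc3ccccc3)cc12)C(F)(F)F | intermediate
24 | [4-(benzyloxy)phenyl]lithium | [Li]c1ccc(OCc2ccccc2)cc1 | intermediate (not isolated)
25 | [4-(benzyloxy)phenyl]tributylstannane | CCCC[Sn](CCCC)(CCCC)c1ccc(OCc2ccccc2)cc1 | intermediate
26 | [(1S)-5,7-bis(benzyloxy)-2-[3,5-bis(benzyloxy)phenyl]-1-[4-(benzyloxy)phenyl]-1H-inden-3-yl][4-(benzyloxy)phenyl]methanone | O=C(c1ccc(OCc2ccccc2)cc1)C1=C(c2cc(OCc3ccccc3)cc(OCc3ccccc3)c2)[C@H](c2ccc(OCc3ccccc3)cc2)c2c(OCc3ccccc3)cc(OCc3ccccc3)cc12 | intermediate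
27 | (4-hydroxyphenyl)[(1R,2R,3R)-2-(3,5-dihydroxyphenyl)-4,6-dihydroxy-3-(4-hydroxyphenyl)-2,3-dihydro-1H-inden-1-yl]methanone | O=C(c1ccc(O)cc1)[C@H]1c2cc(O)cc(O)c2[C@@H](c2ccc(O)cc2)[C@H]1c1cc(O)cc(O)c1 | target

**Step count**
Total: 15 steps. Longest linear sequence: 10 steps (1, 2, 3, 7, 9, 10, 11, 12, 14, 15; the branch 4, 5, 6 is equally long).

**Steps most likely to fail, with fallbacks**

Step 7 (copper-mediated coupling and lactonisation). The electron-rich, doubly ortho-substituted acid may protodecarboxylate, and 6-endo closure to the isocoumarin can compete. The fallback sets out from aldehyde 4 and alkyne 10. Sonogashira coupling (PdCl2(PPh3)2, CuI, Et3N, THF, 60 °C) on the activated ortho-bromo aldehyde gives 2,4-bis(benzyloxy)-6-{[3,5-bis(benzyloxy)phenyl]ethynyl}benzaldehyde F1. Pinnick oxidation (NaClO2, NaH2PO4, 2-methyl-2-butene) then gives acid 11, now isolated. DBU (20 mol%) in MeCN at 80 °C effects the base-catalysed 5-exo-dig lactonisation, and the route is rejoined at 12.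

Step 11 (chirality transfer by the 1,3-hydrogen shift, together with step 10 that feeds it). The proton shuttle is untested on a 2-aryl indenol and may erode the ee. The fallback sets out from indenone 18 and replaces steps 10 and 11 by an asymmetric conjugate reduction with copper hydride: Cu(OAc)2·H2O (5 mol%), (R)-DTBM-SEGPHOS (5.5 mol%), (EtO)2MeSiH, toluene, rt. The ligand enantiomer is chosen so that hydride adds to the C3 face that gives 3R. The product is {[(1R)-5,7-bis(benzyloxy)-2-[3,5-bis(benzyloxy)phenyl]-1-[4-(benzyloxy)phenyl]-1H-inden-3-yl]oxy}diethoxy(methyl)silane F2. Cleavage with Bu4NF/AcOH in THF at 0 °C returns to the route at ketone 21.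

Step 15 (hydrogenation and debenzylation in one operation). The hindered tetrasubstituted alkene may reduce slowly, palladium hydride may move the double bond through C3 and erode the ee, and the ketone may be over-reduced. The fallback sets out from 26 and separates the events. Conjugate reduction with [(Ph3P)CuH]6 in toluene/THF with water (2 equiv) at rt adds hydride to C2 from the face opposite the C3 aryl group, and the copper enolate is protonated kinetically at C1 from the same open face. This gives [4-(benzyloxy)phenyl][(1R,2R,3R)-4,6-bis(benzyloxy)-2-[3,5-bis(benzyloxy)phenyl]-3-[4-(benzyloxy)phenyl]-2,3-dihydro-1H-inden-1-yl]methanone F3. Hydrogenolysis of the benzyl ethers alone (H2 1 atm, 10% Pd/C, EtOAc/MeOH, rt) then arrives at target 27.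

**Further compounds**
F1 | step 7 | 2,4-bis(benzyloxy)-6-{[3,5-bis(benzyloxy)phenyl]ethynyl}benzaldehyde | O=Cc1c(C#Cc2cc(OCc3ccccc3)cc(OCc3ccccc3)c2)cc(OCc2ccccc2)cc1OCc1ccccc1
F2 | step 11 | {[(1R)-5,7-bis(benzyloxy)-2-[3,5-bis(benzyloxy)phenyl]-1-[4-(benzyloxy)phenyl]-1H-inden-3-yl]oxy}diethoxy(methyl)silane | CCO[Si](C)(OCC)OC1=C(c2cc(OCc3ccccc3)cc(OCc3ccccc3)c2)[C@H](c2ccc(OCc3ccccc3)cc2)c2c(OCc3ccccc3)cc(OCc3ccccc3)cc12
F3 | step 15 | [4-(benzyloxy)phenyl][(1R,2R,3R)-4,6-bis(benzyloxy)-2-[3,5-bis(benzyloxy)phenyl]-3-[4-(benzyloxy)phenyl]-2,3-dihydro-1H-inden-1-yl]methanone | O=C(c1ccc(OCc2ccccc2)cc1)[C@H]1c2cc(OCc3ccccc3)cc(OCc3ccccc3)c2[C@@H](c2ccc(OCc3ccccc3)cc2)[C@H]1c1cc(OCc2ccccc2)cc(OCc2ccccc2)c1
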